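**Plan**

- Numbering: ring A is the trimethoxyphenyl group on C7, ring B the benzo ring (C1'–C6'), ring C the dihydrofuran (O, C7, C8, C3', C4').
- Enabling feature: C8 is bonded at once to the ring B carbon C3', to the oxygen-bearing methylene C9 and to the ether carbon C7. This is the imprint of an aryl radical at C3' adding to the inner carbon of a vinyl group on C7, with the terminal carbon then taking up oxygen.
- Cuts, in retrosynthetic order: the C9' oxidation level and C1'–C7' (Heck), then C3'–C8 together with C9–O (radical closure with nitroxide capture), then O4'–C7 (allylic etherification). This leaves an iodinated bromoguaiacol and a cinnamyl carbonate.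
- Forward order: rings A and B are joined through O4'–C7, ring C closes by 5-exo attack of C3' on C8, and the propenol chain is attached at C1' last.
- Stereochemistry: C7 (R) comes from the chiral iridium phosphoramidite catalyst, C8 (S) from induction by C7 in the ring closure (trans), and 7'E from the Heck reaction.

Key step: step 6

Assumption: the ligand L, (Ra,Rc,Rc)-(1,1'-binaphthalene-2,2'-diyl) N,N-bis(1-phenylethyl)phosphoramidite, is taken to deliver the 7R ether with an aryloxide and a cinnamyl carbonate; should the first run show the opposite sense, the (Sa,Sc,Sc) ligand is used and nothing else changes.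

**Route**

Step 1
Reactants: 1 4-bromo-2-methoxyphenol
Product: 2 4-bromo-2-iodo-6-methoxyphenol
Conditions: NIS, TsOH·H2O (cat.), MeCN, 0 °C to rt
Reagents that add atoms: N-iodosuccinimide, O=C1CCC(=O)N1I
Why: Electrophilic aromatic iodination is directed by the hydroxyl group, whose para position is blocked by bromine and one ortho position by methoxy, so iodine should enter the one free ortho position.

Step 2
Reactants: 3 (E)-3-(3,4,5-trimethoxyphenyl)acrylic acid
Product: 4 methyl (E)-3-(3,4,5-trimethoxyphenyl)acrylate
Conditions: MeOH, H2SO4 (cat.), reflux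
Reagents that add atoms: methanol, CO
Why: Fischer esterification in excess methanol should convert the acid into an ester that can be reduced cleanly, with the alkene geometry untouched.

Step 3
Reactants: 4 methyl (E)-3-(3,4,5-trimethoxyphenyl)acrylate
Product: 5 (E)-3-(3,4,5-trimethoxyphenyl)prop-2-en-1-ol
Conditions: iBu2AlH (2.5 equiv), CH2Cl2, −78 °C to 0 °C; aq. potassium sodium tartrate
Reagents that add atoms: none
Why: Hydride reduction with iBu2AlH takes conjugated esters to allylic alcohols by 1,2-addition and should leave the alkene in place.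

Step 4
Reactants: 5 (E)-3-(3,4,5-trimethoxyphenyl)prop-2-en-1-ol
Product: 6 methyl (E)-3-(3,4,5-trimethoxyphenyl)prop-2-en-1-yl carbonate
Conditions: ClCO2Me, pyridine, CH2Cl2, 0 °C
Reagents that add atoms: methyl chloroformate, COC(=O)Cl
Why: Acylation of the primary alcohol with a chloroformate should give the linear allylic carbonate, whose leaving group releases methoxide and carbon dioxide on ionisation in step 5.

Step 5
Reactants: 2 4-bromo-2-iodo-6-methoxyphenol; 6 methyl (E)-3-(3,4,5-trimethoxyphenyl)prop-2-en-1-yl carbonate
Product: 8 (R)-5-bromo-1-iodo-3-methoxy-2-{[1-(3,4,5-trimethoxyphenyl)prop-2-en-1-yl]oxy}benzene, via lithium 4-bromo-2-iodo-6-methoxyphenoxide 7 (not isolated)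
Conditions: 2, LiN(SiMe3)2, THF, 0 °C; then 6, [Ir(cod)Cl]2 (cat.), ligand L (cat.), THF, 50 °C
Reagents that add atoms: none
Why: In this iridium-catalysed enantioselective allylic etherification the aryloxide attacks the aryl-substituted terminus of the allyliridium intermediate from the face opposite the metal, which should give the branched ether, and the chiral phosphoramidite sets the R configuration at C7.

Step 6
Reactants: 8 (R)-5-bromo-1-iodo-3-methoxy-2-{[1-(3,4,5-trimethoxyphenyl)prop-2-en-1-yl]oxy}benzene; 9 2,2,6,6-tetramethylpiperidin-1-oxyl (TEMPO)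
Product: 10 1-{[(2R,3S)-5-bromo-7-methoxy-2-(3,4,5-trimethoxyphenyl)-2,3-dihydrobenzofuran-3-yl]methoxy}-2,2,6,6-tetramethylpiperidine
Conditions: TEMPO (5 equiv), Bu3SnH (3 equiv, in portions), PhH, 60 °C
Reagents that add atoms: none
Why: Hydrogen transfer from Bu3SnH to the nitroxide gives the stannyl radical, which takes iodine from C3'; the aryl radical adds to the inner alkene carbon C8 and the primary C9 radical couples with a second nitroxide, so the C3'–C8 and C9–O bonds form in one operation. The closest known reaction type is the tin hydride and TEMPO mediated aryl radical cyclisation with nitroxide capture of ortho-iodoaryl allyl ethers and N-allyl anilines. Ring C closes in the 5-exo-trig mode, which for an ortho-allyloxyaryl radical is far faster than 6-endo closure or bimolecular capture of the aryl radical. The new stereocentre C8 is controlled by C7: in the chair-like transition state the trimethoxyphenyl group lies pseudo-equatorial, which places the C9 methylene trans to it and should give 8S from 7R. The step needs abstraction of iodine in preference to bromine and nitroxide capture in preference to hydrogen transfer to C9; the first rests on the much faster reaction of stannyl radicals with aryl iodides, helped by excess nitroxide shortening the stannyl radical lifetime, and the second on the near diffusion-controlled radical–nitroxide coupling at a low standing concentration of stannane.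

Step 7
Reactants: 10 1-{[(2R,3S)-5-bromo-7-methoxy-2-(3,4,5-trimethoxyphenyl)-2,3-dihydrobenzofuran-3-yl]methoxy}-2,2,6,6-tetramethylpiperidine
Product: 11 [(2R,3S)-5-bromo-7-methoxy-2-(3,4,5-trimethoxyphenyl)-2,3-dihydrobenzofuran-3-yl]methanol
Conditions: Zn dust, AcOH–THF–H2O (3:1:1), 70 °C
Reagents that add atoms: none
Why: Dissolving-metal reduction cleaves the weak N–O bond of the alkoxyamine to the C9 alcohol and should touch neither stereocentre nor the aryl bromide.

Step 8
Reactants: 11 [(2R,3S)-5-bromo-7-methoxy-2-(3,4,5-trimethoxyphenyl)-2,3-dihydrobenzofuran-3-yl]methanol; 12 methyl acrylate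
Product: 13 methyl (E)-3-[(2R,3S)-3-(hydroxymethyl)-7-methoxy-2-(3,4,5-trimethoxyphenyl)-2,3-dihydrobenzofuran-5-yl]acrylate
Conditions: Pd(OAc)2 (5 mol %), P(o-tol)3 (15 mol %), Et3N, DMF, 100 °C
Reagents that add atoms: none
Why: In the Mizoroki–Heck reaction, oxidative addition of the aryl bromide to zerovalent palladium, syn insertion of the acrylate and syn β-hydride elimination should give the E enoate at C1', and the free primary alcohol is tolerated.

Step 9
Reactants: 13 methyl (E)-3-[(2R,3S)-3-(hydroxymethyl)-7-methoxy-2-(3,4,5-trimethoxyphenyl)-2,3-dihydrobenzofuran-5-yl]acrylate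
Product: 14 (7R,8S,7'E)-3,4,5,5'-tetramethoxy-4',7-epoxy-8,3'-neolign-7'-ene-9,9'-diol
Conditions: iBu2AlH (4 equiv), CH2Cl2, −78 °C to −20 °C; aq. potassium sodium tartrate
Reagents that add atoms: none
Why: 1,2-Reduction of the conjugated ester with iBu2AlH (one equivalent is consumed by the free hydroxyl) should give the E allylic alcohol without change at C7 or C8.

**Compound list**

1 | 4-bromo-2-methoxyphenol | COc1cc(Br)ccc1O | starting material
2 | 4-bromo-2-iodo-6-methoxyphenol | COc1cc(Br)cc(I)c1O | intermediate
3 | (E)-3-(3,4,5-trimethoxyphenyl)acrylic acid | COc1cc(/C=C/C(=O)O)cc(OC)c1OC | starting material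
4 | methyl (E)-3-(3,4,5-trimethoxyphenyl)acrylate | COC(=O)/C=C/c1cc(OC)c(OC)c(OC)c1 | intermediate
5 | (E)-3-(3,4,5-trimethoxyphenyl)prop-2-en-1-ol | COc1cc(/C=C/CO)cc(OC)c1OC | intermediate
6 | methyl (E)-3-(3,4,5-trimethoxyphenyl)prop-2-en-1-yl carbonate | COC(=O)OC/C=C/c1cc(OC)c(OC)c(OC)c1 | intermediate
7 | lithium 4-bromo-2-iodo-6-methoxyphenoxide | [Li+].[O-]c1c(I)cc(Br)cc1OC | intermediate
8 | (R)-5-bromo-1-iodo-3-methoxy-2-{[1-(3,4,5-trimethoxyphenyl)prop-2-en-1-yl]oxy}benzene | COc1cc([C@@H](C=C)Oc2c(I)cc(Br)cc2OC)cc(OC)c1OC | intermediate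
9 | 2,2,6,6-tetramethylpiperidin-1-oxyl (TEMPO) | CC1(C)CCCC(C)(C)N1[O] | starting material
10 | 1-{[(2R,3S)-5-bromo-7-methoxy-2-(3,4,5-trimethoxyphenyl)-2,3-dihydrobenzofuran-3-yl]methoxy}-2,2,6,6-tetramethylpiperidine | COc1cc([C@@H]2Oc3c(OC)cc(Br)cc3[C@H]2CON4C(C)(C)CCCC4(C)C)cc(OC)c1OC | intermediate
11 | [(2R,3S)-5-bromo-7-methoxy-2-(3,4,5-trimethoxyphenyl)-2,3-dihydrobenzofuran-3-yl]methanol | COc1cc([C@@H]2Oc3c(OC)cc(Br)cc3[C@H]2CO)cc(OC)c1OC | intermediate
12 | methyl acrylate | C=CC(=O)OC | starting material
13 | methyl (E)-3-[(2R,3S)-3-(hydroxymethyl)-7-methoxy-2-(3,4,5-trimethoxyphenyl)-2,3-dihydrobenzofuran-5-yl]acrylate | COc1cc([C@@H]2Oc3c(OC)cc(/C=C/C(=O)OC)cc3[C@H]2CO)cc(OC)c1OC | intermediate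
14 | (7R,8S,7'E)-3,4,5,5'-tetramethoxy-4',7-epoxy-8,3'-neolign-7'-ene-9,9'-diol | COc1cc([C@@H]2Oc3c(OC)cc(/C=C/CO)cc3[C@H]2CO)cc(OC)c1OC | target

**Step count**

Total: 9 steps. Longest linear sequence: 8 steps (3 to 14 through steps 2 to 9).

**Steps most likely to fail**

Step 6. The ring closure is irreversible, so a modest kinetic preference for the trans arrangement cannot be corrected within the step, and the two epimers may be hard to separate. The fallback sets out from 10 together with its C8 epimer and sets C8 under thermodynamic control. Oxidation of the alkoxyamine mixture with mCPBA (CH2Cl2, 0 °C) should turn the CH2–O–N unit into the aldehyde. This gives (2R,3R)-5-bromo-7-methoxy-2-(3,4,5-trimethoxyphenyl)-2,3-dihydrobenzofuran-3-carbaldehyde F1 (trans) beside (2R,3S)-5-bromo-7-methoxy-2-(3,4,5-trimethoxyphenyl)-2,3-dihydrobenzofuran-3-carbaldehyde F2 (cis). DBU (cat., CH2Cl2, rt) should equilibrate the acidic C8 position towards F1. Ring opening by β-elimination would be the reverse of a 5-endo-trig closure and is not expected, so C7 should keep its configuration. Reduction with NaBH4 (MeOH, 0 °C) comes back to the route at alcohol 11, and step 7 is then not needed.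

Step 5. Attack of the doubly ortho-substituted, halogenated aryloxide on the allyliridium intermediate may be slow. The product ether may also re-ionise, because this aryloxide is a fair leaving group, which would erode both the branched selectivity and the enantiomeric purity. The fallback sets out from phenol 2 and commercial 3,4,5-trimethoxybenzaldehyde and forms the O4'–C7 bond by substitution with inversion. Addition of CH2=CHMgBr (THF, 0 °C) to the aldehyde should give racemic 1-(3,4,5-trimethoxyphenyl)prop-2-en-1-ol F3. Lipase-mediated kinetic resolution (Candida antarctica lipase B, vinyl acetate, hexane, rt) is expected to acetylate the R enantiomer to (R)-1-(3,4,5-trimethoxyphenyl)prop-2-en-1-yl acetate F5, following the usual enantiopreference of lipases for secondary alcohols. This leaves (S)-1-(3,4,5-trimethoxyphenyl)prop-2-en-1-ol F4, which is separated. A Mitsunobu reaction of F4 with 2 (PPh3, diisopropyl azodicarboxylate, THF, 0 °C) should then give the R ether and so comes back to the route at 8.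

Step 8. Oxidative addition of the electron-rich aryl bromide may be slow, and the long heating then needed invites loss of bromine or decomposition of the benzylic ether. The fallback sets out from 11 and attaches the complete side chain in one operation. A Stille coupling with commercial (E)-3-(tributylstannyl)prop-2-en-1-ol (Pd(PPh3)4, toluene, 100 °C) should transfer the E hydroxypropenyl group with retention of alkene geometry. It comes back to the route at the target 14, so that step 9 is not needed and no compound outside the list is formed (F0).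

**Further compounds**

F1 | step 6 | (2R,3R)-5-bromo-7-methoxy-2-(3,4,5-trimethoxyphenyl)-2,3-dihydrobenzofuran-3-carbaldehyde | COc1cc([C@@H]2Oc3c(OC)cc(Br)cc3[C@H]2C=O)cc(OC)c1OC
F2 | step 6 | (2R,3S)-5-bromo-7-methoxy-2-(3,4,5-trimethoxyphenyl)-2,3-dihydrobenzofuran-3-carbaldehyde | COc1cc([C@@H]2Oc3c(OC)cc(Br)cc3[C@@H]2C=O)cc(OC)c1OC
F3 | step 5 | racemic 1-(3,4,5-trimethoxyphenyl)prop-2-en-1-ol | COc1cc(C(O)C=C)cc(OC)c1OC
F4 | step 5 | (S)-1-(3,4,5-trimethoxyphenyl)prop-2-en-1-ol | COc1cc([C@H](C=C)O)cc(OC)c1OC
F5 | step 5 | (R)-1-(3,4,5-trimethoxyphenyl)prop-2-en-1-yl acetate | COc1cc([C@@H](C=C)OC(C)=O)cc(OC)c1OC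
F0 | step 8 | none | none
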